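**Retrosynthetic overview**

1. Target 16 ⇐ methyl ester 15 ⇐ hemiketal-masked diketone 14 by double methylenation (both 1,1-disubstituted alkenes are made last).
2. 14 ⇐ 8-prenylchromanone 10 + enone 12 by dearomative Michael addition at C-8 of ring A; this sets C-8, and a temporary C–O hemiketal ring relays the configuration to C-2'.
3. 10 ⇐ 8 ⇐ tricycle 6 by C-prenylation and by asymmetric conjugate reduction/methanolysis of the coumarin lactone (sets the side-chain centre).
4. Key disconnection, O1–C2 of ring B: 6 ⇐ 8-tigloylcoumarin 5 by asymmetric intramolecular oxa-Michael addition (sets C-2 and C-3, cis); the lactone C–O tether leaves 7-OH as the only possible nucleophile.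
5. 5 ⇐ coumarin 3 ⇐ phloroglucinol 1. Ring order: lactone ring (temporary) → ring B (dihydropyranone) → hemiketal ring (temporary); ring A is the phloroglucinol ring, dearomatised in step 7.

Assumption: the target is taken as the C5-enol tautomer drawn in the SMILES; for steps 4 and 7 the named catalyst antipode is the one expected to give the stated centre, and the mirror-image (or pseudo-enantiomeric) catalyst is used if a test run shows the opposite sense.

Conventions: chromanone locants (O1, C2, C3, C4, C4a, C5–C8, C8a) are used from compound 8 on; C-1' and C-2' are the first two carbons of the ten-carbon chain on C-8. Catalyst Q = 3-[3,5-bis(trifluoromethyl)anilino]-4-[(9-deoxy-epi-quinin-9-yl)amino]cyclobut-3-ene-1,2-dione.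

**Route**

Step 1
Reactants: 1 phloroglucinol; 2 ethyl 3-oxohexanoate
Product: 3 5,7-dihydroxy-4-propyl-2H-chromen-2-one
Conditions: conc. H2SO4, 0 °C → rt
Reagents that add atoms: none
Why: Pechmann condensation (transesterification, ring hydroxyalkylation, dehydration) on the symmetric triol gives the 4-propylcoumarin, whose lactone C–O bond later blocks one of the two oxygens next to the acyl group.

Step 2
Reactants: 3 5,7-dihydroxy-4-propyl-2H-chromen-2-one; 4 tigloyl chloride
Product: 5 5,7-dihydroxy-8-[(E)-2-methylbut-2-enoyl]-4-propyl-2H-chromen-2-one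
Conditions: AlCl3 (4 equiv), PhNO2, 25 °C
Reagents that add atoms: none
Why: Friedel–Crafts acylation of 5,7-dihydroxy-4-alkylcoumarins goes mainly to C-8 (between the lactone oxygen and 7-OH), and the low temperature keeps the enone open; the minor 6-acyl isomer is removed by chromatography.

Step 3
Reactants: 5 5,7-dihydroxy-8-[(E)-2-methylbut-2-enoyl]-4-propyl-2H-chromen-2-one
Product: 6 (8R,9S)-5-hydroxy-8,9-dimethyl-4-propyl-8,9-dihydro-2H,10H-pyrano[2,3-f]chromene-2,10-dione
Conditions: (−)-quinine (20 mol%), PhCl, 15 °C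
Reagents that add atoms: none
Why: Key C–O bond formation by base-catalysed intramolecular 6-endo oxa-Michael addition: only 7-OH is free next to the enone, the quinine–phenoxide ion pair selects the enone face to give the (R) O–CH(CH3) centre, and kinetic protonation of the enol gives the cis (S) α-centre, the sense recalled for quinine with tigloylcoumarins of this type.

Step 4
Reactants: 6 (8R,9S)-5-hydroxy-8,9-dimethyl-4-propyl-8,9-dihydro-2H,10H-pyrano[2,3-f]chromene-2,10-dione
Product: 8 methyl (3S)-3-[(2R,3S)-5,7-dihydroxy-2,3-dimethyl-4-oxo-3,4-dihydro-2H-chromen-6-yl]hexanoate, via dihydrocoumarin lactone 7 (not isolated)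
Conditions: Cu(OAc)2 (5 mol%), (R)-DTBM-SEGPHOS (5.5 mol%), (EtO)2MeSiH (3 equiv), t-BuOH (2 equiv), THF, 0 °C; then HCl in MeOH, 0 °C → rt
Reagents that add atoms: methanol, CO
Why: Ligand-controlled CuH conjugate reduction of the unsaturated lactone (ligand = (R)-5,5'-bis[di(3,5-di-tert-butyl-4-methoxyphenyl)phosphino]-4,4'-bi-1,3-benzodioxole) delivers hydride to C-4 and sets the (S) side-chain centre, and acid methanolysis then opens the lactone, driven by the new 5-OH···O=C4 chelate; the di-ortho-substituted aryl ketone is expected to react more slowly.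

Step 5
Reactants: 8 methyl (3S)-3-[(2R,3S)-5,7-dihydroxy-2,3-dimethyl-4-oxo-3,4-dihydro-2H-chromen-6-yl]hexanoate; 9 prenyl bromide (1-bromo-3-methylbut-2-ene)
Product: 10 methyl (3S)-3-[(2R,3S)-5,7-dihydroxy-2,3-dimethyl-8-(3-methylbut-2-en-1-yl)-4-oxo-3,4-dihydro-2H-chromen-6-yl]hexanoate
Conditions: NaOMe (2 equiv), MeOH, −10 °C
Reagents that add atoms: none
Why: C-alkylation of the phloroglucinol-type phenoxide in a protic solvent (SN2 at the primary allylic bromide) at C-8, the only unsubstituted ring carbon; the 5-phenoxide lowers the acidity of H-3, which protects the cis-chromanone.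

Step 6
Reactants: 11 methyl vinyl ketone (2 equiv)
Product: 12 3-methylideneheptane-2,6-dione
Conditions: 1,4-diazabicyclo[2.2.2]octane (10 mol%), THF, rt
Reagents that add atoms: none
Why: Amine-catalysed Rauhut–Currier (Baylis–Hillman-type) head-to-tail dimerisation of the vinyl ketone.

Step 7
Reactants: 10 methyl (3S)-3-[(2R,3S)-5,7-dihydroxy-2,3-dimethyl-8-(3-methylbut-2-en-1-yl)-4-oxo-3,4-dihydro-2H-chromen-6-yl]hexanoate; 12 3-methylideneheptane-2,6-dione
Product: 14 7-O,2'-cyclic hemiketal of methyl (3S)-3-[(2R,3S,8R)-8-[(2R)-2-acetyl-5-oxohexyl]-5-hydroxy-2,3-dimethyl-8-(3-methylbut-2-en-1-yl)-4,7-dioxo-3,4,7,8-tetrahydro-2H-chromen-6-yl]hexanoate, via open-chain Michael adduct 13 (not isolated)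
Conditions: catalyst Q (10 mol%), toluene, −20 °C; then pyridinium p-toluenesulfonate (20 mol%), CHCl3, 40 °C
Reagents that add atoms: none
Why: Proposed new method: a catalytic asymmetric dearomative Michael addition with built-in hemiketalisation, in which the quinuclidine nitrogen deprotonates the acidic 7-OH, the squaramide N–H pair binds the enone carbonyl and C-8 (ortho to the phenoxide and less hindered than C-6) attacks the methylene carbon on the face left open in the chiral ion pair, setting C-8 (R); the new 7-enol then closes onto the 2'-acetyl group to a six-membered hemiketal, which stops retro-Michael re-aromatisation, removes the acidic enol so the catalyst turns over, and relays configuration because the C-8 prenyl group is forced axial on the new ring (C-8a lies anti to the ring oxygen) so that only the (R)-C-2' epimer can hold its 3-oxobutyl chain equatorial, and acid equilibration of C-2' through the cyclic enol ether funnels both epimers to 14; the closest known reactions are cinchona-squaramide dearomative Michael additions of 2-naphthols, chiral phase-transfer alkylative dearomatisation of acylphloroglucinols and the Michael/hemiketal cascades of 4-hydroxycoumarins with enones.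

Step 8
Reactants: 14 7-O,2'-cyclic hemiketal of the diketone ester
Product: 15 methyl (3S)-3-[(2R,3S,8R)-5-hydroxy-2,3-dimethyl-8-(3-methylbut-2-en-1-yl)-8-[(2R)-5-methyl-2-(prop-1-en-2-yl)hex-5-en-1-yl]-4,7-dioxo-3,4,7,8-tetrahydro-2H-chromen-6-yl]hexanoate
Conditions: Ph3PCH3Br (5 equiv), KN(SiMe3)2 (5 equiv), THF, −20 → 0 °C
Reagents that add atoms: methyltriphenylphosphonium bromide, C[P+](c1ccccc1)(c1ccccc1)c1ccccc1.[Br-]
Why: Double Wittig methylenation: base opens the hemiketal to its keto-enolate tautomer, the delocalised ring anion shields the ring carbonyls and H-3, and addition of the small ylide to the two methyl ketones is expected to outrun enolisation at C-2'.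

Step 9
Reactants: 15 methyl ester of the target
Product: 16 (3S)-3-[(2R,3S,8R)-5-hydroxy-2,3-dimethyl-8-(3-methylbut-2-en-1-yl)-8-[(2R)-5-methyl-2-(prop-1-en-2-yl)hex-5-en-1-yl]-4,7-dioxo-3,4,7,8-tetrahydro-2H-chromen-6-yl]hexanoic acid
Conditions: LiOH·H2O (3 equiv), THF–H2O, 0 °C → rt; then 1 M HCl
Reagents that add atoms: lithium hydroxide, [Li+].[OH-]
Why: Saponification of the unhindered methyl ester; the substrate sits as its vinylogous-acid enolate, which does not undergo E1cB opening of ring B, so the cis-chromanone and C-8 are left alone.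

**Compound list**

1 | phloroglucinol (benzene-1,3,5-triol) | Oc1cc(O)cc(O)c1 | starting material
2 | ethyl 3-oxohexanoate | CCCC(=O)CC(=O)OCC | starting material
3 | 5,7-dihydroxy-4-propyl-2H-chromen-2-one | CCCC1=CC(=O)Oc2cc(O)cc(O)c12 | intermediate
4 | tigloyl chloride [(E)-2-methylbut-2-enoyl chloride] | C/C=C(\C)C(=O)Cl | starting material
5 | 5,7-dihydroxy-8-[(E)-2-methylbut-2-enoyl]-4-propyl-2H-chromen-2-one | CCCC1=CC(=O)Oc2c1c(O)cc(O)c2C(=O)/C(C)=C/C | intermediate
6 | (8R,9S)-5-hydroxy-8,9-dimethyl-4-propyl-8,9-dihydro-2H,10H-pyrano[2,3-f]chromene-2,10-dione (cis-dimethylpyranone fused through O-7/C-8 of the coumarin) | CCCC1=CC(=O)Oc2c1c(O)cc1O[C@H](C)[C@H](C)C(=O)c12 | intermediate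
7 | (4S,8R,9S)-5-hydroxy-8,9-dimethyl-4-propyl-3,4,8,9-tetrahydro-2H,10H-pyrano[2,3-f]chromene-2,10-dione (not isolated) | CCC[C@H]1CC(=O)Oc2c1c(O)cc1O[C@H](C)[C@H](C)C(=O)c12 | intermediate
8 | methyl (3S)-3-[(2R,3S)-5,7-dihydroxy-2,3-dimethyl-4-oxo-3,4-dihydro-2H-chromen-6-yl]hexanoate | COC(=O)C[C@H](CCC)c1c(O)cc2O[C@H](C)[C@H](C)C(=O)c2c1O | intermediate
9 | prenyl bromide (1-bromo-3-methylbut-2-ene) | CC(C)=CCBr | starting material
10 | methyl (3S)-3-[(2R,3S)-5,7-dihydroxy-2,3-dimethyl-8-(3-methylbut-2-en-1-yl)-4-oxo-3,4-dihydro-2H-chromen-6-yl]hexanoate | COC(=O)C[C@H](CCC)c1c(O)c(CC=C(C)C)c2O[C@H](C)[C@H](C)C(=O)c2c1O | intermediate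
11 | methyl vinyl ketone (but-3-en-2-one) | C=CC(C)=O | starting material
12 | 3-methylideneheptane-2,6-dione | CC(=O)CCC(=C)C(C)=O | intermediate
13 | methyl (3S)-3-[(2R,3S,8R)-8-(2-acetyl-5-oxohexyl)-5-hydroxy-2,3-dimethyl-8-(3-methylbut-2-en-1-yl)-4,7-dioxo-3,4,7,8-tetrahydro-2H-chromen-6-yl]hexanoate, both C-2' epimers (not isolated) | CC(=O)CCC(C[C@@]1(CC=C(C)C)C(=O)C([C@@H](CCC)CC(=O)OC)=C(O)C2=C1O[C@H](C)[C@H](C)C2=O)C(C)=O | intermediate
14 | 7-O,2'-cyclic hemiketal of 13 with target configuration at C-8 and C-2' (2-hydroxy-2-methyl-3-(3-oxobutyl)dihydropyran ring through O-7, the acetyl carbon, C-2', C-1', C-8 and C-7; anomeric mixture) | CC(=O)CC[C@@H]1C[C@@]2(CC=C(C)C)C(OC1(C)O)=C([C@@H](CCC)CC(=O)OC)C(=O)C3=C2O[C@H](C)[C@H](C)C3=O | intermediate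
15 | methyl (3S)-3-[(2R,3S,8R)-5-hydroxy-2,3-dimethyl-8-(3-methylbut-2-en-1-yl)-8-[(2R)-5-methyl-2-(prop-1-en-2-yl)hex-5-en-1-yl]-4,7-dioxo-3,4,7,8-tetrahydro-2H-chromen-6-yl]hexanoate | C=C(C)CC[C@H](C[C@@]1(CC=C(C)C)C(=O)C([C@@H](CCC)CC(=O)OC)=C(O)C2=C1O[C@H](C)[C@H](C)C2=O)C(=C)C | intermediate
16 | (3S)-3-[(2R,3S,8R)-5-hydroxy-2,3-dimethyl-8-(3-methylbut-2-en-1-yl)-8-[(2R)-5-methyl-2-(prop-1-en-2-yl)hex-5-en-1-yl]-4,7-dioxo-3,4,7,8-tetrahydro-2H-chromen-6-yl]hexanoic acid (CNP0294320.1) | C=C(C)CC[C@H](C[C@@]1(CC=C(C)C)C(=O)C([C@@H](CCC)CC(=O)O)=C(O)C2=C1O[C@H](C)[C@H](C)C2=O)C(=C)C | target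

**Step count**

Total step count: 9. Longest linear sequence: 8 (steps 1–5 and 7–9; step 6 is a one-step side branch).

**Steps most likely to fail, with fallbacks**

Step 7 (the proposed new reaction). Face selectivity at C-8 may be low, the adduct may revert by retro-Michael re-aromatisation during the acid equilibration, or the hemiketal relay may give a poor C-2' ratio. The fallback uses known chemistry, sets out from 8 and comes back to the route at 14; it makes the two C–C bonds at C-8 in the reverse order. Phenol 8 is added through its free C-8 to enone 12 with Et3N in MeOH, an ordinary Michael C-alkylation of a phloroglucinol-type ring, to give the aromatic diketone ester F1 as both C-2' epimers. F1 is then prenylated at the now substituted C-8 by palladium-catalysed asymmetric allylic dearomatisation (Pd2(dba)3, (R,R)-DACH-phenyl Trost ligand, prenyl methyl carbonate, toluene, 0 °C), which gives 13. Compound 13 is equilibrated with pyridinium p-toluenesulfonate as in step 7; if that ratio is poor, the C-2' epimers of 14 are separated by chromatography and the unwanted one is recycled with DBU.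

Step 4. The copper hydride may also reduce the chromanone carbonyl, or give low selectivity on this electron-rich coumarin. The fallback sets out from 6 and comes back at 8 and relies on separation instead of catalyst control. Non-selective conjugate reduction with [(Ph3P)CuH]6 in wet toluene gives 7 together with its C-4 epimer, the (4R)-lactone F2. Methanolysis with HCl in MeOH then gives 8 together with the (3R)-ester F3. Because 6 is already a single enantiomer these are diastereomers, and 8 is isolated by preparative HPLC or crystallisation.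

Step 8. The basic ylide may partly epimerise C-2', or leave the more hindered 2'-acetyl group unreacted. The fallback sets out from 14 and comes back at 15 and replaces the Wittig reaction by a Peterson olefination through a non-basic organocerium reagent. Me3SiCH2MgCl premixed with anhydrous CeCl3 in THF at −78 °C adds to both ketones (the hemiketal opens as its alkoxide) to give the bis(β-hydroxysilane) F4. HF·pyridine in MeCN at 0 °C then eliminates both silanols to give 15.

**Further compounds**

F1 | step 7 | methyl (3S)-3-[(2R,3S)-8-(2-acetyl-5-oxohexyl)-5,7-dihydroxy-2,3-dimethyl-4-oxo-3,4-dihydro-2H-chromen-6-yl]hexanoate, both C-2' epimers | COC(=O)C[C@H](CCC)c1c(O)c(CC(CCC(C)=O)C(C)=O)c2O[C@H](C)[C@H](C)C(=O)c2c1O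
F2 | step 4 | (4R,8R,9S)-5-hydroxy-8,9-dimethyl-4-propyl-3,4,8,9-tetrahydro-2H,10H-pyrano[2,3-f]chromene-2,10-dione | CCC[C@@H]1CC(=O)Oc2c1c(O)cc1O[C@H](C)[C@H](C)C(=O)c12
F3 | step 4 | methyl (3R)-3-[(2R,3S)-5,7-dihydroxy-2,3-dimethyl-4-oxo-3,4-dihydro-2H-chromen-6-yl]hexanoate | COC(=O)C[C@@H](CCC)c1c(O)cc2O[C@H](C)[C@H](C)C(=O)c2c1O
F4 | step 8 | bis(β-hydroxysilane) from double Me3SiCH2 addition to the two methyl ketones of 14 (open-chain form, carbinol centres unassigned) | C[Si](C)(C)CC(C)(O)CC[C@H](C[C@@]1(CC=C(C)C)C(=O)C([C@@H](CCC)CC(=O)OC)=C(O)C2=C1O[C@H](C)[C@H](C)C2=O)C(C)(O)C[Si](C)(C)C
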